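Readings and results come from a simulation from invented constants, noise included.

Watch the fork, not the clock. You asked for a quick number on these set-ups, so here is mine, from the runs so far.

| flask | substrate | coupling partner | remark | time |
|---|---|---|---|---|
| Sunday's | 0.10 M | 1.8 equiv | run made earlier |  |
| Saturday's | 0.050 M | 1.8 equiv | run made earlier |  |
| Thursday's | 0.075 M | 1.8 equiv | run made earlier |  |
| Tuesday's | 0.10 M | 2.7 equiv | run made earlier |  |
| spring | 0.10 M | 1.80 equiv (fed, over 12.0 d) | all but coupling partner at the start; coupling partner goes in evenly over 12.0 d, the run ends at 12 d | 12 d |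
| summer | 0.10 M (fed, over 12.0 d) | 1.80 equiv | a stirred flask in which substrate is dosed at a steady rate over 12.0 d without added volume, worked up at 12 d | 12 d |
| dusk | 0.10 M | 1.80 equiv | everything together in a closed stirred flask, run for 12 d | 12 d |
| winter | 0.10 M | 1.80 equiv | one stirred flow tank at steady state, fed with the mixture as stated, mean residence time 12 d |  |

| run | time / d | target / % | substrate / % |
|---|---|---|---|
| Sunday's | 1.04 | 21.5 | 21.8 |
| Sunday's | 3.00 | 35.6 | 1.6 |
| Sunday's | 6.00 | 36.5 | 0.3 |
| Sunday's | 8.00 | 35.8 | 0 |
| Sunday's | 12.0 | 36.3 | 0.2 |
| Saturday's | 3.00 | 47.9 | 3.1 |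
| Saturday's | 6.00 | 49.9 | 0 |
| Saturday's | 8.00 | 50.9 | 0.7 |
| Saturday's | 12.0 | 51.3 | 0 |
| Saturday's | 15.0 | 50.9 | 0 |
| Thursday's | 3.00 | 41.0 | 1.9 |
| Thursday's | 6.00 | 42.0 | 0 |
| Thursday's | 8.00 | 43.2 | 0 |
| Thursday's | 12.0 | 42.8 | 0 |
| Thursday's | 15.0 | 42.2 | 0 |
| Tuesday's | 3.00 | 30.2 | 0.6 |
| Tuesday's | 6.00 | 29.9 | 0.2 |
| Tuesday's | 8.00 | 29.3 | 0 |
| Tuesday's | 12.0 | 30.1 | 1.2 |
| Tuesday's | 15.0 | 30.3 | 0.3 |

(each reading ± 0.5 percentage points)

- the stated concentrations are those of everything mixed, before any reaction; amounts are the same in each set-up
- the feed brings no volume worth counting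
- the earlier runs were made in a closed, stirred flask

- the set-up with the highest amount of target at the outlet or at the end, in percent of the substrate put in ("none" if the first two lie within 2 percentage points) (spring / summer / dusk / winter / none)
- amount of target at the outlet or at the end, in percent of the substrate put in, spring
- amount of target at the outlet or at the end, in percent of the substrate put in, summer
- amount of target at the outlet or at the end, in percent of the substrate put in, dusk
- amount of target at the outlet or at the end, in percent of the substrate put in, winter

I follow one substrate molecule and count its losing odds: molecules lost per molecule of target kept, which is one over the yield, minus one. Sunday's plateau of 36.2% gives odds of 1.76. Tuesday's plateau of 30.0%, with more partner, gives 2.34, so each equivalent of partner costs 0.639 at this charge. Taking the partner's cost away leaves 0.612, the rest odds: the losing odds of a substrate that meets no partner at 0.10 M. Saturday's run, at 0.050 M, leaves less, 0.374, so I read this loss as substrate meeting target.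

Dusk repeats Sunday's run, so I say 36.2%. In spring, Sunday's substrate reading of 1.6% at 3.00 d sets my window, and I take the partner fed over it to average half of what has gone in by the end of that window, 0.225 equivalents. That gives odds of 0.756 and a yield of 57.0%. Summer has Sunday's partner charge, and I take its target to climb as in Sunday's run, so I keep 36.2%. In the winter tank at steady state, substrate meets target at its outlet level throughout, whereas in Sunday's run target climbs from nothing, so I count the rest odds twice, giving odds of 2.37. With Sunday's first reading taken as a loss constant of 1.46 d⁻¹, I reckon the tank at 28.0%.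

The forecast says spring 60%, summer 41%, dusk 36.3%, winter 45%, best spring, holding that “target is stable once formed”. We share the winner and part most on winter.

The flask gives spring 56.3%, summer 30.4%, dusk 36.6%, winter 26.2%, best spring.

    intermediate A ⇌ intermediate B (K = 0.120, k = 0.00160 min⁻¹)
    intermediate A → target (k = 0.00180 min⁻¹)
    substrate + target → side product B (k = 0.00490 M⁻¹ min⁻¹)
    substrate + coupling partner → side product A (k = 0.00350 M⁻¹ min⁻¹)
    substrate → intermediate A (k = 4.30 × 10⁻⁴ min⁻¹)
    2 substrate → self-condensation product (k = 3.80 × 10⁻⁶ M⁻¹ min⁻¹)

At dusk's charged concentrations, substrate's half-life toward side product A by that step alone is 0.76 d, shorter than its 1.1 d toward intermediate A by that step alone, and target's half-life against substrate by that step alone, 0.98 d, is of like size. With my partner cost taken away, spring's 56.3% leaves rest odds of 0.634 against my 0.612, and winter's 26.2%, over my tank conversion, leaves 1.46 against my 1.22.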